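**Plan**
- Retrosynthesis: the O7 methoxymethyl acetal is cut first, then the two aryl–CH2 bonds C8–C1'' (ring A) and C3'–C1''' (ring B) are cut together, each prenyl group going back to a phenolic oxygen.
- Enabling feature: C8 is para to O5 on ring A and is reachable from O5 through C6, the one open ortho carbon (C4a is substituted). C3' is ortho to O4' on ring B. An O5 prenyl ether (Claisen, then Cope) and an O4' 1,1-dimethylallyl ether (one Claisen) therefore deliver normal prenyl groups to the right carbons.
- The three ether bonds (O5–prenyl, O4'–tertiary allyl, O7–MOM) are then cut back to (2S)-naringenin (1), using the acidity order 7-OH > 4'-OH > chelated 5-OH.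
- Forward: no ring is built. The intact flavanone is etherified at O7, O4' and O5 in that order, one heating operation makes both C–C bonds, and mild acid frees O7.
- Stereochemistry: the only stereocenter, C2 (S), comes with naringenin and is never touched; conditions avoid the free-phenoxide and strong-base media that open the pyranone ring.

Key step: step 5

Assumption: (2S)-naringenin is taken as the commercially supplied single enantiomer, and its enantiomeric purity should be confirmed by chiral HPLC before use because 4'-hydroxyflavanones epimerize at C2 in basic media.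

**Step 1**
Reactants: 1 (2S)-naringenin
Product: 2 (2S)-7-O-(methoxymethyl)naringenin
Conditions: MOMCl (1.05 equiv), i-Pr2NEt (1.2 equiv), THF, 0 °C
Reagents that add atoms: chloromethyl methyl ether, COCCl
Why: Williamson-type O-alkylation under amine base: the 7-hydroxyl is para to the C4 carbonyl and the most acidic phenol, whereas the 5-hydroxyl is hydrogen-bonded to C4=O and the 4'-hydroxyl is an ordinary phenol, so one equivalent of MOMCl at 0 °C should etherify O7 selectively without opening the pyranone ring.

**Step 2**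
Reactants: 3 2-methylbut-3-en-2-ol
Product: 5 methyl 2-methylbut-3-en-2-yl carbonate, via lithium 2-methylbut-3-en-2-olate 4 (not isolated)
Conditions: n-BuLi, THF, −78 °C; then ClCO2Me, −78 °C to rt
Reagents that add atoms: methyl chloroformate, COC(=O)Cl; n-butyllithium, [Li]CCCC (lithium of intermediate 4 only)
Why: O-acylation of the lithium alkoxide of a tertiary allylic alcohol with a chloroformate is the standard preparation of allylic carbonates for palladium-catalysed allylation.

**Step 3**
Reactants: 2 (2S)-7-O-(methoxymethyl)naringenin; 5 methyl 2-methylbut-3-en-2-yl carbonate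
Product: 6 (2S)-5-hydroxy-7-(methoxymethoxy)-2-[4-(2-methylbut-3-en-2-yloxy)phenyl]chroman-4-one
Conditions: Pd(PPh3)4 (5 mol%), 5 (1.5 equiv), THF, 4 Å MS, 0 °C to rt
Reagents that add atoms: none
Why: Tsuji–Trost O-allylation: zerovalent palladium ionizes carbonate 5 with loss of CO2 and methoxide, the methoxide deprotonates only the free 4'-phenol (the 5-hydroxyl stays chelated), and the phenoxide attacks the more substituted terminus of the 1,1-dimethylallyl palladium intermediate to give the tertiary ether under kinetic control with no added base.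

**Step 4**
Reactants: 6 (2S)-5-hydroxy-7-(methoxymethoxy)-2-[4-(2-methylbut-3-en-2-yloxy)phenyl]chroman-4-one; 7 prenol (3-methylbut-2-en-1-ol)
Product: 8 (2S)-7-(methoxymethoxy)-5-(3-methylbut-2-enyloxy)-2-[4-(2-methylbut-3-en-2-yloxy)phenyl]chroman-4-one
Conditions: PPh3, DIAD, THF, 0 °C to rt
Reagents that add atoms: none
Why: Mitsunobu etherification of the only remaining hydroxyl: the chelated 5-phenol protonates the PPh3–DIAD betaine and then displaces Ph3PO from the prenyloxyphosphonium ion at the primary carbon (SN2), under near-neutral conditions that avoid the base-induced opening of 5-hydroxyflavanones to chalcones.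

**Step 5**
Reactants: 8 (2S)-7-(methoxymethoxy)-5-(3-methylbut-2-enyloxy)-2-[4-(2-methylbut-3-en-2-yloxy)phenyl]chroman-4-one
Product: 11 (2S)-7-O-(methoxymethyl)euchrestaflavanone A, via ring A ortho-dienone 9 (not isolated), via 8-prenyl ring B ether 10 (not isolated)
Conditions: Eu(fod)3 (15 mol%), PhCl, argon, 60 °C, then 100 °C
Reagents that add atoms: none
Why: Coordination of the oxophilic trivalent europium centre of Eu(fod)3 to the C4 ketone and the neighbouring O5 ether oxygen polarizes the O5–allyl bond, so a chair-like aromatic Claisen [3,3] shift delivers the allyl unit, inverted, to C6 (dienone 9); the crowded 1,1-dimethylallyl group on the sp3 carbon C6 then moves on by a Cope [3,3] shift to C8, where it is again a normal prenyl group (new C8–C1'' bond), and enolization gives the hydrogen-bonded 5-phenol 10. At the higher temperature the tertiary allyl ether on ring B undergoes one ortho-Claisen shift to C3' (new C3'–C1''' bond) followed by tautomerization to the phenol. The closest known reactions are the Eu(fod)3-promoted para-Claisen–Cope rearrangement of 5-O-prenylflavanones and the thermal or Eu(fod)3-catalysed ortho-Claisen rearrangement of aryl 1,1-dimethylallyl ethers. No ring is closed and no stereocenter is created, and C2 is a spectator under these neutral aprotic conditions. The selectivity required is positional: on ring A the quaternary C4a leaves C6 as the only ortho outlet and C8 as the only para terminus, with europium chelation favouring the Cope shift over enolization of 9, and on ring B the 3' and 5' carbons are equivalent so either ortho shift gives the same product.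

**Step 6**
Reactants: 11 (2S)-7-O-(methoxymethyl)euchrestaflavanone A
Product: 12 euchrestaflavanone A
Conditions: 3 M aq. HCl, MeOH, 40 °C
Reagents that add atoms: none
Why: Acid-catalysed transacetalization of the aryl methoxymethyl ether with methanol releases the 7-phenol, and dilute acid at 40 °C should be too weak to protonate the trisubstituted prenyl alkenes (chroman formation) or to open the flavanone ring, so C2 stays (S).

**Compound list**
1 | (2S)-naringenin, (2S)-5,7-dihydroxy-2-(4-hydroxyphenyl)chroman-4-one | O=C1C[C@@H](c2ccc(O)cc2)Oc2cc(O)cc(O)c12 | starting material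
2 | (2S)-7-O-(methoxymethyl)naringenin, (2S)-5-hydroxy-2-(4-hydroxyphenyl)-7-(methoxymethoxy)chroman-4-one | O=C1C[C@@H](c2ccc(O)cc2)Oc2cc(OCOC)cc(O)c12 | intermediate
3 | 2-methylbut-3-en-2-ol | C=CC(C)(C)O | starting material
4 | lithium 2-methylbut-3-en-2-olate | C=CC(C)(C)[O-].[Li+] | intermediate (not isolated)
5 | methyl 2-methylbut-3-en-2-yl carbonate | C=CC(C)(C)OC(=O)OC | intermediate
6 | (2S)-5-hydroxy-7-(methoxymethoxy)-2-[4-(2-methylbut-3-en-2-yloxy)phenyl]chroman-4-one | C=CC(C)(C)Oc1ccc(cc1)[C@@H]2CC(=O)c3c(O)cc(OCOC)cc3O2 | intermediate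
7 | prenol (3-methylbut-2-en-1-ol) | CC(C)=CCO | starting material
8 | (2S)-7-(methoxymethoxy)-5-(3-methylbut-2-enyloxy)-2-[4-(2-methylbut-3-en-2-yloxy)phenyl]chroman-4-one | C=CC(C)(C)Oc1ccc(cc1)[C@@H]2CC(=O)c3c(OCC=C(C)C)cc(OCOC)cc3O2 | intermediate
9 | ring A ortho-dienone, (2S)-7-(methoxymethoxy)-6-(2-methylbut-3-en-2-yl)-2-[4-(2-methylbut-3-en-2-yloxy)phenyl]-2,3-dihydro-4H-chromene-4,5(6H)-dione (both C6 epimers) | C=CC(C)(C)Oc1ccc(cc1)[C@@H]2CC(=O)C3=C(O2)C=C(OCOC)C(C3=O)C(C)(C)C=C | intermediate (not isolated)
10 | 8-prenyl ring B ether, (2S)-5-hydroxy-7-(methoxymethoxy)-8-(3-methylbut-2-enyl)-2-[4-(2-methylbut-3-en-2-yloxy)phenyl]chroman-4-one | C=CC(C)(C)Oc1ccc(cc1)[C@@H]2CC(=O)c3c(O)cc(OCOC)c(CC=C(C)C)c3O2 | intermediate (not isolated)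
11 | (2S)-7-O-(methoxymethyl)euchrestaflavanone A, (2S)-5-hydroxy-2-[4-hydroxy-3-(3-methylbut-2-enyl)phenyl]-7-(methoxymethoxy)-8-(3-methylbut-2-enyl)chroman-4-one | CC(C)=CCc1cc([C@@H]2CC(=O)c3c(O)cc(OCOC)c(CC=C(C)C)c3O2)ccc1O | intermediate
12 | euchrestaflavanone A, (2S)-5,7-dihydroxy-2-[4-hydroxy-3-(3-methylbut-2-enyl)phenyl]-8-(3-methylbut-2-enyl)chroman-4-one | CC(C)=CCc1cc([C@@H]2CC(=O)c3c(O)cc(O)c(CC=C(C)C)c3O2)ccc1O | target

**Step count and risks**
Total steps: 6. Longest linear sequence: 5 steps (steps 1, 3, 4, 5 and 6 from naringenin); step 2 is a one-step side branch.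

Steps most likely to fail:

1. Step 5. Dienone 9 may enolize before the Cope shift, which would leave the group at C6 as a 1,1-dimethylallyl substituent. The europium Lewis acid may also ionize the tertiary allyl ether on ring B at the temperature its shift needs, with loss of the C5 unit. Fallback, setting out from 6 and coming back at 12: the two shifts are separated and the ring B shift is run first without Lewis acid. Compound 6 is heated in o-xylene at 130 °C so that only the ortho-Claisen shift occurs, giving (2S)-7-O-(methoxymethyl)-3'-prenylnaringenin F1. The freed 4'-phenol is capped with MOMCl and i-Pr2NEt in CH2Cl2 at 0 °C to give (2S)-7,4'-di-O-(methoxymethyl)-3'-prenylnaringenin F2. Mitsunobu reaction with prenol 7 (PPh3, DIAD, THF) gives (2S)-5-O-prenyl-7,4'-di-O-(methoxymethyl)-3'-prenylnaringenin F3. Eu(fod)3 (10 mol%) in CHCl3 at 60 °C then has to effect only the ring A Claisen–Cope relay, giving (2S)-7,4'-di-O-(methoxymethyl)euchrestaflavanone A F4. Methanolic HCl removes both acetals and the route is rejoined at 12.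

2. Step 3. The phenoxide may attack the unsubstituted allyl terminus, or palladium may re-ionize the tertiary ether and funnel it to the linear O-prenyl isomer. Fallback, setting out from 2 and coming back at 6: the tertiary ether is made by propargylation and semi-reduction instead of allylic substitution. Compound 2 is treated with 3-chloro-3-methylbut-1-yne, CuCl2 (cat.) and DBU in MeCN at −5 °C to give (2S)-5-hydroxy-7-(methoxymethoxy)-2-[4-(2-methylbut-3-yn-2-yloxy)phenyl]chroman-4-one F5. Semi-hydrogenation of the alkyne (H2, Pd/CaCO3 poisoned with Pb(OAc)2, quinoline, EtOAc) returns the route at 6.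

3. Step 6. Acid may protonate a prenyl alkene, leading to cyclization onto the neighbouring phenol (chroman formation) or addition of methanol, before the acetal is fully cleaved. Fallback, setting out from 1 and coming back at 12: O7 is carried as a silyl ether that is removed by fluoride instead of acid. Naringenin 1 with TIPSCl and imidazole in DMF at 0 °C should give (2S)-7-O-(triisopropylsilyl)naringenin F6. Pd(PPh3)4 with carbonate 5 gives (2S)-5-hydroxy-2-[4-(2-methylbut-3-en-2-yloxy)phenyl]-7-(triisopropylsilyloxy)chroman-4-one F7. Mitsunobu reaction with prenol 7 gives (2S)-5-(3-methylbut-2-enyloxy)-2-[4-(2-methylbut-3-en-2-yloxy)phenyl]-7-(triisopropylsilyloxy)chroman-4-one F8. The Eu(fod)3 cascade of step 5 gives (2S)-7-O-(triisopropylsilyl)euchrestaflavanone A F9. Bu4NF buffered with AcOH in THF at 0 °C then gives 12.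

**Further compounds**
F1 | step 5 | (2S)-7-O-(methoxymethyl)-3'-prenylnaringenin | CC(C)=CCc1cc([C@@H]2CC(=O)c3c(O)cc(OCOC)cc3O2)ccc1O
F2 | step 5 | (2S)-7,4'-di-O-(methoxymethyl)-3'-prenylnaringenin | CC(C)=CCc1cc([C@@H]2CC(=O)c3c(O)cc(OCOC)cc3O2)ccc1OCOC
F3 | step 5 | (2S)-5-O-prenyl-7,4'-di-O-(methoxymethyl)-3'-prenylnaringenin | CC(C)=CCc1cc([C@@H]2CC(=O)c3c(OCC=C(C)C)cc(OCOC)cc3O2)ccc1OCOC
F4 | step 5 | (2S)-7,4'-di-O-(methoxymethyl)euchrestaflavanone A | CC(C)=CCc1cc([C@@H]2CC(=O)c3c(O)cc(OCOC)c(CC=C(C)C)c3O2)ccc1OCOC
F5 | step 3 | (2S)-5-hydroxy-7-(methoxymethoxy)-2-[4-(2-methylbut-3-yn-2-yloxy)phenyl]chroman-4-one | C#CC(C)(C)Oc1ccc(cc1)[C@@H]2CC(=O)c3c(O)cc(OCOC)cc3O2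
F6 | step 6 | (2S)-7-O-(triisopropylsilyl)naringenin | O=C1C[C@@H](c2ccc(O)cc2)Oc2cc(O[Si](C(C)C)(C(C)C)C(C)C)cc(O)c12
F7 | step 6 | (2S)-5-hydroxy-2-[4-(2-methylbut-3-en-2-yloxy)phenyl]-7-(triisopropylsilyloxy)chroman-4-one | C=CC(C)(C)Oc1ccc(cc1)[C@@H]2CC(=O)c3c(O)cc(O[Si](C(C)C)(C(C)C)C(C)C)cc3O2
F8 | step 6 | (2S)-5-(3-methylbut-2-enyloxy)-2-[4-(2-methylbut-3-en-2-yloxy)phenyl]-7-(triisopropylsilyloxy)chroman-4-one | C=CC(C)(C)Oc1ccc(cc1)[C@@H]2CC(=O)c3c(OCC=C(C)C)cc(O[Si](C(C)C)(C(C)C)C(C)C)cc3O2
F9 | step 6 | (2S)-7-O-(triisopropylsilyl)euchrestaflavanone A | CC(C)=CCc1cc([C@@H]2CC(=O)c3c(O)cc(O[Si](C(C)C)(C(C)C)C(C)C)c(CC=C(C)C)c3O2)ccc1O
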